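## The problem

The target (24) is a biflavone in which C6 of an acacetin unit (unit 1, unprimed locants) is bonded to C8'' of a genkwanin unit (unit 2, double-primed locants). The biaryl bond carries four ortho substituents (O5 and O7 on one side, the 7''-methoxyl and O1'' on the other), so any reaction that joins two finished flavones at this bond meets severe hindrance. There is no stereocentre, so nothing has to be controlled by anything else and the difficulty is regiochemical: 6 against 8 on unit 1, and 8'' against 6'' on unit 2. The oxygen pattern is differentiated: 4'-OMe and 7''-OMe must stay while O5, O7, O5'' and O4''' end as free phenols. This rules out global demethylation and calls for protecting groups that leave under neutral conditions. Both pyranone rings are vinylogous esters that open with hydroxide or amines, a 5-hydroxyflavone can exchange its C6 and C8 substituents in hot acid, and ketene or diazo intermediates tolerate no free phenol. The feature that opens the plan is ring A of unit 2: C5'' bears OH, C6'' bears H, C7'' bears OMe, C8'' bears the aryl group, and C8a''–C4a'' is at the same time the C2=C3 bond of a 4-pyranone. That is the pattern obtained when a ketene carbonyl (C5''), the two carbons of methoxyacetylene (C6'', C7''), an aryl-bearing ketene α-carbon (C8'') and a pyranone double bond are joined in a benzannulation.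

## Retrosynthesis

**24 from 23.** The three O–benzyl bonds on O5, O7 and O4''' are cut. Benzyl is chosen over methyl or acetal groups because the two methyl ethers of the target must survive the deprotection and hydrogenolysis is neutral. The forward step only asks that palladium and hydrogen leave the two flavone C2=C3 bonds alone.

**23 from 16 and 19.** Four bonds of ring A of unit 2 are cut: C8''–C8a'', C5''–C6'', C7''–C8'' and C4a''–C5''. Forward, diazo ketone 16 rearranges to ketene 20, which adds methoxyacetylene (19) to give cyclobutenone 21; this opens to dienylketene 22 and closes onto the pyranone. Compared with a biaryl coupling of two flavones, the hindered C6–C8'' bond is never made between two arenes; it is carried through as the bond from the arene to a benzylic and then a diazo carbon. Compared with closing ring C of unit 2 last, the pyranone is present before ring A exists, so O1'' sits on C8a'' with no choice between two phenols. The precursor lacks a ring and the whole 5''-OH/7''-OMe pattern. The forward reaction must tolerate a ketene α-carbon bearing a 2,6-dialkoxyaryl group and must accept a pyranone double bond as the terminus of the electrocyclization.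

**19 from 17.** Methoxyacetylene (19) is not an article of commerce in useful form and is traced to chloroacetaldehyde dimethyl acetal (17) by double elimination.

**16 from 15.** The C=N2 unit is removed to leave the methylene ketone 15. The methylene group is flanked by the aryl group and the pyranonyl ketone, so direct diazo transfer from a sulfonyl azide is expected without prior activation.

**15 from 6 and 12, by way of 13.** The bond between the benzylic carbon and the ketone carbon is cut. An ester on the benzylic carbon serves as a removable activating group: the enolate of arylacetate 6 is acylated by pyranone ester 12 to give β-keto ester 13, which loses the tert-butyl group and CO2 via acid 14. This divides the molecule into a unit 1 fragment and a pyranone fragment of similar size. The forward reaction asks that the enolate attack the ester carbonyl of 12 and not the pyranone ring.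

**6 from 4 and 5; 4 from 1.** The C6–CH2 bond is cut to aryl iodide 4 and the zinc enolate 5. The carbon transferred is small and primary, so this coupling is much less demanding than an aryl–aryl coupling at the same position. Iodide 4 comes from acacetin (1) by way of 2 and 3. The order is 7-O-benzylation (2), iodination (3), then 5-O-benzylation (4), because a free 5-OH directs iodine to C6 while an O5 ether would send it to C8.

**12 from 9 and 10; 9 from 7 and 8.** The pyranone is opened at O1–C2 to triketo ester 11, which is cut into diketone 9 and diethyl oxalate (10). Diketone 9 is cut into 4'-(benzyloxy)acetophenone (7) and ethyl acetate (8). All three pieces are commercial, and the benzyl ether on the future O4''' is in place from the start.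

## Roads not taken

Alternative 1: The C6–C8'' bond is traced to a C8–C8'' bond. The 8,8''-linked isomer A2 would be heated in aqueous acid so that the pyranone of unit 1 opens at O1–C2, the acyl group rotates and the former O5 recloses on C2, moving the aryl group from C8 to C6 and giving A1, the 5''-O-methyl ether of 24. A final selective cleavage of the peri 5''-methyl ether would follow. Its merits are real: C8 is the easy position to halogenate on an O5-alkylated flavone, both halves come from known flavones, and the step count to A1 could well be lower than the 12 steps proposed here. Its weak points are that the isomerization is an equilibrium between A2 and A1 with no structural bias toward the 6-linked side, that the two isomers are very alike and hard to separate, and that hot acid endangers the methyl ether that keeps unit 2 from isomerizing as well. Making the unsymmetrical A2 also still requires a cross-coupling that forms a biaryl bond with four ortho substituents, so the central steric problem is only moved. The chosen plan has an untested key step to set against this, but it fixes the position of every substituent by the connectivity of its precursors and needs neither an equilibrium nor a late selective demethylation.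

Alternative 2: The C6–C8'' bond is cut directly, with the two flavones held together by a methylene bridge between O5 and O7''. The 8''-iodide A4 would add oxidatively to zerovalent palladium and arylate C6–H in a seven-membered transition state to give the bridged biflavone A3. This is the best-precedented key step of the four plans (intramolecular direct arylation closing a dibenzodioxepine), it is fully convergent from two commercial flavone skeletons, and the tether allows only C6 to be reached; in those respects it is better than the chosen plan. Its cost lies around the key step. The mixed formaldehyde acetal has to be built on the poorly nucleophilic, chelated 5-OH. The bridge then has to be opened with a Lewis acid strong enough to threaten the benzyl ethers. O7'' must finally be methylated selectively in the presence of the freed 5-OH. The chosen plan sets against this that the 7''-methoxyl arrives with the alkyne and that no tether has to be made or removed.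

Alternative 3: Ring A of unit 2 is again made from an open chain, but through a polyketide-type route. Mg(OMe)2 would open the lactone of the 3-aryl-4-methoxy-2-pyrone A6, and the carbanion between the two ketones would attack the methyl ester to form C4a''–C8a'', giving the 2',6'-dihydroxy-4'-methoxy-3'-aryl chalcone A5. The pyrone-to-acylphloroglucinol conversion is known chemistry, and like the chosen plan it carries the hindered biaryl bond through as an unhindered bond to a non-aromatic carbon. The decisive weakness comes afterwards: A5 has two hydroxyl groups ortho to the cinnamoyl group, and oxidative closure of ring C can use either. Closure through the hydroxyl next to the aryl group gives the wanted 8''-linked flavone, but that hydroxyl is the more hindered one, so the 6''-linked isomer is the likelier product. A6 is also an elaborate precursor in its own right. The chosen plan avoids the choice altogether because the pyranone oxygen is already bonded to the future C8a'' before ring A is formed; what it pays for this is the unproven electrocyclization onto a pyranone.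

Key step: step 11

Assumption: the target is drawn without a descriptor for the hindered C6–C8'' axis, so the axis is formed without control and 24 is taken as the racemate.

## Route

Step 1
Reactants: 1 acacetin (5,7-dihydroxy-2-(4-methoxyphenyl)-4H-chromen-4-one)
Product: 2 7-O-benzylacacetin (7-(benzyloxy)-5-hydroxy-2-(4-methoxyphenyl)-4H-chromen-4-one)
Conditions: BnBr (1.1 equiv), K2CO3, acetone, reflux
Reagents that add atoms: benzyl bromide, BrCc1ccccc1
Why: Williamson etherification; the 7-OH, para to the carbonyl and the most acidic phenol, is alkylated while the 5-OH stays held in its hydrogen bond to C4=O under these mild conditions.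

Step 2
Reactants: 2 7-O-benzylacacetin
Product: 3 7-(benzyloxy)-5-hydroxy-6-iodo-2-(4-methoxyphenyl)-4H-chromen-4-one
Conditions: BnMe3N·ICl2 (1.1 equiv), CaCO3, CH2Cl2–MeOH, rt
Reagents that add atoms: benzyltrimethylammonium dichloroiodate, C[N+](C)(C)Cc1ccccc1.Cl[I-]Cl
Why: Electrophilic aromatic iodination; with the 5-OH free, dichloroiodate delivers iodine ortho to the chelated phenol at C6 of 5-hydroxy-7-alkoxyflavones, whereas O5-alkylated flavones react at C8, which is why iodination precedes the second benzylation. CaCO3 takes up the HCl.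

Step 3
Reactants: 3 7-(benzyloxy)-5-hydroxy-6-iodo-2-(4-methoxyphenyl)-4H-chromen-4-one
Product: 4 5,7-bis(benzyloxy)-6-iodo-2-(4-methoxyphenyl)-4H-chromen-4-one
Conditions: BnBr (2 equiv), Cs2CO3, DMF, 60 °C
Reagents that add atoms: benzyl bromide, BrCc1ccccc1
Why: Williamson etherification of the chelated, iodine-flanked 5-OH, which needs the stronger base and warm DMF. Both oxygens must be capped because a free phenol next to C6 would trap the ketene of step 11 as a lactone.

Step 4
Reactants: 4 5,7-bis(benzyloxy)-6-iodo-2-(4-methoxyphenyl)-4H-chromen-4-one; 5 tert-butyl (bromozincio)acetate (commercial Reformatsky reagent solution)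
Product: 6 tert-butyl 2-[5,7-bis(benzyloxy)-2-(4-methoxyphenyl)-4-oxo-4H-chromen-6-yl]acetate
Conditions: 5 (2.5 equiv), Pd2(dba)3 (2.5 mol %), XPhos (10 mol %), THF, 65 °C
Reagents that add atoms: none
Why: Negishi-type coupling of a Reformatsky reagent (palladium-catalysed α-arylation of an ester zinc enolate); oxidative addition of the aryl iodide to zerovalent palladium bearing the bulky biarylphosphine is followed by transfer of a small primary carbon, far less demanding than an aryl–aryl coupling at this position. The weakly basic zinc enolate leaves the chromone untouched.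

Step 5
Reactants: 7 4'-(benzyloxy)acetophenone; 8 ethyl acetate
Product: 9 1-[4-(benzyloxy)phenyl]butane-1,3-dione
Conditions: NaH (2.5 equiv), 8 (excess), THF, reflux; then aq. HCl
Reagents that add atoms: none
Why: Crossed Claisen condensation of the methyl ketone enolate with ethyl acetate, driven to completion by deprotonation of the 1,3-diketone.

Step 6
Reactants: 9 1-[4-(benzyloxy)phenyl]butane-1,3-dione; 10 diethyl oxalate
Product: 12 ethyl 6-[4-(benzyloxy)phenyl]-4-oxo-4H-pyran-2-carboxylate, via triketo ester 11 (not isolated)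
Conditions: NaOEt (2.2 equiv), EtOH, 0 °C → rt; then HCl, EtOH, reflux
Reagents that add atoms: none
Why: Claisen condensation at the terminal methyl group of the diketone (acylation at the central carbon is reversible) gives the 2,4,6-triketo ester, and acid closes it by cyclodehydration to the 4-pyranone, the classical route to 6-arylcomanic esters. The aryl benzyl ether tolerates ethanolic HCl.

Step 7
Reactants: 6 tert-butyl 2-[5,7-bis(benzyloxy)-2-(4-methoxyphenyl)-4-oxo-4H-chromen-6-yl]acetate; 12 ethyl 6-[4-(benzyloxy)phenyl]-4-oxo-4H-pyran-2-carboxylate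
Product: 13 tert-butyl 2-[5,7-bis(benzyloxy)-2-(4-methoxyphenyl)-4-oxo-4H-chromen-6-yl]-3-{6-[4-(benzyloxy)phenyl]-4-oxo-4H-pyran-2-yl}-3-oxopropanoate (racemic, enolizable)
Conditions: LiN(SiMe3)2 (2.2 equiv), THF, −78 °C; then 12 (1.1 equiv), −78 → −20 °C; AcOH quench
Reagents that add atoms: none
Why: Crossed Claisen condensation between the preformed lithium enolate of 6 and the non-enolizable, strongly activated ester of 12; the second equivalent of base takes up the acidic β-keto ester and keeps the condensation from reversing. Low temperature should favour attack at the ester carbonyl over conjugate addition to the pyranone.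

Step 8
Reactants: 13 tert-butyl β-keto ester from step 7
Product: 15 2-[5,7-bis(benzyloxy)-2-(4-methoxyphenyl)-4-oxo-4H-chromen-6-yl]-1-{6-[4-(benzyloxy)phenyl]-4-oxo-4H-pyran-2-yl}ethan-1-one, via β-keto acid 14 (not isolated)
Conditions: TFA–CH2Cl2 (1:4), 0 °C → rt; then toluene, 60 °C
Reagents that add atoms: none
Why: Acidolysis of the tert-butyl ester with loss of 2-methylpropene, then decarboxylation of the β-keto acid through its cyclic six-membered transition state. Brief, cold acid is chosen to spare the acid-sensitive 5-O-benzyl ether.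

Step 9
Reactants: 15 methylene ketone from step 8
Product: 16 2-diazo-2-[5,7-bis(benzyloxy)-2-(4-methoxyphenyl)-4-oxo-4H-chromen-6-yl]-1-{6-[4-(benzyloxy)phenyl]-4-oxo-4H-pyran-2-yl}ethan-1-one
Conditions: 4-acetamidobenzenesulfonyl azide (1.3 equiv), DBU (1.5 equiv), MeCN, 0 °C → rt, dark
Reagents that add atoms: 4-acetamidobenzenesulfonyl azide, CC(=O)Nc1ccc(cc1)S(=O)(=O)N=[N+]=[N-]
Why: Regitz diazo transfer; the methylene group flanked by the aryl group and the ketone is deprotonated by DBU and the enolate takes the diazo group from the sulfonyl azide, as with deoxybenzoins.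

Step 10
Reactants: 17 chloroacetaldehyde dimethyl acetal (2-chloro-1,1-dimethoxyethane)
Product: 19 methoxyacetylene (methoxyethyne), via sodium methoxyethynide 18 (not isolated)
Conditions: NaNH2 (3 equiv), liq. NH3, −33 °C; then aq. NH4Cl, −60 °C → rt, distilled into cold toluene
Reagents that add atoms: none
Why: Double elimination; amide removes methanol and then HCl from the chloroacetal, and the ynol ether is held as its sodium acetylide until the quench, the standard preparation of methoxyacetylene. The volatile product is used at once as a toluene solution.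

Step 11
Reactants: 16 diazo ketone from step 9; 19 methoxyacetylene
Product: 23 5,7-bis(benzyloxy)-6-{2-[4-(benzyloxy)phenyl]-5-hydroxy-7-methoxy-4-oxo-4H-chromen-8-yl}-2-(4-methoxyphenyl)-4H-chromen-4-one, via ketene 20 (not isolated), via cyclobutenone 21 (not isolated), via dienylketene 22 (not isolated)
Conditions: 19 (6 equiv), toluene, sealed tube, dark, 80 → 110 °C
Reagents that add atoms: none
Why: Proposed new method: on heating, 16 should lose N2 with 1,2-shift of the pyranonyl group (Wolff rearrangement, making C8''–C8a'') to give ketene 20, whose electrophilic carbonyl carbon bonds to the nucleophilic CH carbon of ynol ether 19 while its α-carbon bonds to the C–OMe carbon, a (2+2) cycloaddition that makes C5''–C6'' and C7''–C8'' in cyclobutenone 21. Cyclobutenone 21 then opens by 4π electrocyclic cleavage of its C5''–C8'' bond to dienylketene 22, and ring A closes by a thermal, disrotatory 6π electrocyclization between the ketene carbon and C3 of the pyranone (C4a''–C5''), after which enolization gives the phenol and restores the chromone. The closest known reaction type is the Danheiser benzannulation of α-diazo ketones with alkoxyalkynes, together with the thermal conversion of diarylketenes and alkoxyacetylenes into 3-alkoxy-1-naphthols. What has not been shown is a 4-pyranone C2=C3 bond as the 2π terminus; it is reasonable because C3 is the electron-rich β-carbon of a vinylogous ester and meets the electrophilic ketene carbon with matched polarity. No stereocenter is formed, since the quaternary carbon of 21 is transient and racemic and the biaryl axis is not controlled. The methoxyl is placed on C7'' by the polarity of the ynol ether in the cycloaddition. The site of ring closure is fixed because both ortho positions of the unit 1 aryl group carry benzyloxy groups, and the isomer of 22 with the ketene cis to that aryl group can only return to 21 and reopen until it leaves through the productive isomer. The benzyl ethers on O5 and O7 keep phenols away from the ketene, and the new 5''-OH is hydrogen-bonded to C4''=O and so a poor ketene trap.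

Step 12
Reactants: 23 tribenzyl ether from step 11
Product: 24 5,7-dihydroxy-6-[5-hydroxy-2-(4-hydroxyphenyl)-7-methoxy-4-oxo-4H-chromen-8-yl]-2-(4-methoxyphenyl)-4H-chromen-4-one (target)
Conditions: H2 (1 atm), 10% Pd/C, THF–MeOH, rt
Reagents that add atoms: none
Why: Hydrogenolysis of the three aryl benzyl ethers over palladium; the methyl ethers are untouched, and the flavone C2=C3 bonds, conjugated to a carbonyl and an aryl ring, should not be reduced at 1 atm and room temperature.

## Compound list

1 | acacetin, 5,7-dihydroxy-2-(4-methoxyphenyl)-4H-chromen-4-one | COc1ccc(cc1)-c1cc(=O)c2c(O)cc(O)cc2o1 | starting material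
2 | 7-(benzyloxy)-5-hydroxy-2-(4-methoxyphenyl)-4H-chromen-4-one | COc1ccc(cc1)-c1cc(=O)c2c(O)cc(OCc3ccccc3)cc2o1 | intermediate
3 | 7-(benzyloxy)-5-hydroxy-6-iodo-2-(4-methoxyphenyl)-4H-chromen-4-one | COc1ccc(cc1)-c1cc(=O)c2c(O)c(I)c(OCc3ccccc3)cc2o1 | intermediate
4 | 5,7-bis(benzyloxy)-6-iodo-2-(4-methoxyphenyl)-4H-chromen-4-one | COc1ccc(cc1)-c1cc(=O)c2c(OCc3ccccc3)c(I)c(OCc3ccccc3)cc2o1 | intermediate
5 | tert-butyl (bromozincio)acetate | CC(C)(C)OC(=O)C[Zn]Br | starting material
6 | tert-butyl 2-[5,7-bis(benzyloxy)-2-(4-methoxyphenyl)-4-oxo-4H-chromen-6-yl]acetate | COc1ccc(cc1)-c1cc(=O)c2c(OCc3ccccc3)c(CC(=O)OC(C)(C)C)c(OCc3ccccc3)cc2o1 | intermediate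
7 | 4'-(benzyloxy)acetophenone | CC(=O)c1ccc(OCc2ccccc2)cc1 | starting material
8 | ethyl acetate | CCOC(C)=O | starting material
9 | 1-[4-(benzyloxy)phenyl]butane-1,3-dione | CC(=O)CC(=O)c1ccc(OCc2ccccc2)cc1 | intermediate
10 | diethyl oxalate | CCOC(=O)C(=O)OCC | starting material
11 | ethyl 6-[4-(benzyloxy)phenyl]-2,4,6-trioxohexanoate (not isolated) | CCOC(=O)C(=O)CC(=O)CC(=O)c1ccc(OCc2ccccc2)cc1 | intermediate
12 | ethyl 6-[4-(benzyloxy)phenyl]-4-oxo-4H-pyran-2-carboxylate | CCOC(=O)c1cc(=O)cc(-c2ccc(OCc3ccccc3)cc2)o1 | intermediate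
13 | tert-butyl 2-[5,7-bis(benzyloxy)-2-(4-methoxyphenyl)-4-oxo-4H-chromen-6-yl]-3-{6-[4-(benzyloxy)phenyl]-4-oxo-4H-pyran-2-yl}-3-oxopropanoate (racemic) | COc1ccc(cc1)-c1cc(=O)c2c(OCc3ccccc3)c(C(C(=O)OC(C)(C)C)C(=O)c3cc(=O)cc(-c4ccc(OCc5ccccc5)cc4)o3)c(OCc3ccccc3)cc2o1 | intermediate
14 | 2-[5,7-bis(benzyloxy)-2-(4-methoxyphenyl)-4-oxo-4H-chromen-6-yl]-3-{6-[4-(benzyloxy)phenyl]-4-oxo-4H-pyran-2-yl}-3-oxopropanoic acid (racemic, not isolated) | COc1ccc(cc1)-c1cc(=O)c2c(OCc3ccccc3)c(C(C(O)=O)C(=O)c3cc(=O)cc(-c4ccc(OCc5ccccc5)cc4)o3)c(OCc3ccccc3)cc2o1 | intermediate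
15 | 2-[5,7-bis(benzyloxy)-2-(4-methoxyphenyl)-4-oxo-4H-chromen-6-yl]-1-{6-[4-(benzyloxy)phenyl]-4-oxo-4H-pyran-2-yl}ethan-1-one | COc1ccc(cc1)-c1cc(=O)c2c(OCc3ccccc3)c(CC(=O)c3cc(=O)cc(-c4ccc(OCc5ccccc5)cc4)o3)c(OCc3ccccc3)cc2o1 | intermediate
16 | 2-diazo-2-[5,7-bis(benzyloxy)-2-(4-methoxyphenyl)-4-oxo-4H-chromen-6-yl]-1-{6-[4-(benzyloxy)phenyl]-4-oxo-4H-pyran-2-yl}ethan-1-one | COc1ccc(cc1)-c1cc(=O)c2c(OCc3ccccc3)c(C(=[N+]=[N-])C(=O)c3cc(=O)cc(-c4ccc(OCc5ccccc5)cc4)o3)c(OCc3ccccc3)cc2o1 | intermediate
17 | chloroacetaldehyde dimethyl acetal | COC(CCl)OC | starting material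
18 | sodium methoxyethynide (not isolated) | [Na+].[C-]#COC | intermediate
19 | methoxyacetylene | COC#C | intermediate
20 | 2-[5,7-bis(benzyloxy)-2-(4-methoxyphenyl)-4-oxo-4H-chromen-6-yl]-2-{6-[4-(benzyloxy)phenyl]-4-oxo-4H-pyran-2-yl}ethen-1-one, the aryl(pyranonyl)ketene (not isolated) | COc1ccc(cc1)-c1cc(=O)c2c(OCc3ccccc3)c(C(=C=O)c3cc(=O)cc(-c4ccc(OCc5ccccc5)cc4)o3)c(OCc3ccccc3)cc2o1 | intermediate
21 | 4-[5,7-bis(benzyloxy)-2-(4-methoxyphenyl)-4-oxo-4H-chromen-6-yl]-4-{6-[4-(benzyloxy)phenyl]-4-oxo-4H-pyran-2-yl}-3-methoxycyclobut-2-en-1-one (racemic, not isolated) | COc1ccc(cc1)-c1cc(=O)c2c(OCc3ccccc3)c(C5(C(=O)C=C5OC)c6cc(=O)cc(-c7ccc(OCc8ccccc8)cc7)o6)c(OCc3ccccc3)cc2o1 | intermediate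
22 | (3E)-4-[5,7-bis(benzyloxy)-2-(4-methoxyphenyl)-4-oxo-4H-chromen-6-yl]-4-{6-[4-(benzyloxy)phenyl]-4-oxo-4H-pyran-2-yl}-3-methoxybuta-1,3-dien-1-one, ketene cis to the pyranonyl group (not isolated) | O=C=C/C(OC)=C(/c1c(OCc2ccccc2)cc2oc(cc(=O)c2c1OCc1ccccc1)-c1ccc(OC)cc1)c1cc(=O)cc(-c2ccc(OCc3ccccc3)cc2)o1 | intermediate
23 | 5,7-bis(benzyloxy)-6-{2-[4-(benzyloxy)phenyl]-5-hydroxy-7-methoxy-4-oxo-4H-chromen-8-yl}-2-(4-methoxyphenyl)-4H-chromen-4-one | COc1ccc(cc1)-c1cc(=O)c2c(OCc3ccccc3)c(-c3c(OC)cc(O)c4c(=O)cc(-c5ccc(OCc6ccccc6)cc5)oc34)c(OCc3ccccc3)cc2o1 | intermediate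
24 | 5,7-dihydroxy-6-[5-hydroxy-2-(4-hydroxyphenyl)-7-methoxy-4-oxo-4H-chromen-8-yl]-2-(4-methoxyphenyl)-4H-chromen-4-one | COc1ccc(-c2cc(=O)c3c(O)c(-c4c(OC)cc(O)c5c(=O)cc(-c6ccc(O)cc6)oc45)c(O)cc3o2)cc1 | target

## Step count and risks

Total: 12 steps. Longest linear sequence: 9 steps (steps 1, 2, 3, 4, 7, 8, 9, 11, 12, from acacetin); steps 5–6 and step 10 are side branches.

**Step 11 (key step, proposed new method).** Several processes can divert the material before ring A closes:
- carbene-type insertion into a benzylic C–H bond, or attack of a benzyloxy oxygen on the carbene, instead of clean Wolff migration;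
- dipolar cycloaddition of the diazo group with the electron-rich alkyne;
- a slow (2+2) addition at the hindered ketene, leaving time for ketene dimerization;
- an electrocyclization onto the pyranone slower than oligomerization of the dienylketene.

The fallback uses only known reaction types and makes the biaryl bond by a Suzuki–Miyaura coupling of two hindered partners. It sets out from iodide 4 and from commercial genkwanin (5,4'-dihydroxy-7-methoxyflavone, COc1cc(O)c2c(=O)cc(-c3ccc(O)cc3)oc2c1). Both phenols of genkwanin are benzylated (BnBr, K2CO3, DMF, 80 °C) to 5-(benzyloxy)-2-[4-(benzyloxy)phenyl]-7-methoxy-4H-chromen-4-one F1. Iodination at C8, the position taken once O5 is alkylated (I2, AgOCOCF3, CH2Cl2), gives 5-(benzyloxy)-2-[4-(benzyloxy)phenyl]-8-iodo-7-methoxy-4H-chromen-4-one F2. Miyaura borylation (B2pin2, KOAc, PdCl2(dppf), dioxane, 90 °C) gives the 8-(pinacolato)boryl flavone F3. Coupling of F3 with 4 (Pd(OAc)2, SPhos, K3PO4, toluene–H2O, 100 °C) gives the 5,7,5'',4'''-tetra-O-benzyl ether of the target F4, and hydrogenolysis (H2, 10% Pd/C) returns to the route at 24.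

**Step 4.** Oxidative addition and transmetalation at the di-ortho-alkoxy iodide may be slow, so that protodeiodination by adventitious proton sources overtakes the coupling. The fallback sets out from 4 and introduces the two carbons as an allyl group. Stille coupling with allyltributylstannane (Pd(PPh3)4, DMF, 90 °C) gives 6-allyl-5,7-bis(benzyloxy)-2-(4-methoxyphenyl)-4H-chromen-4-one F5. Lemieux–Johnson cleavage (OsO4 cat., NaIO4, 2,6-lutidine, dioxane–H2O) gives 2-[5,7-bis(benzyloxy)-2-(4-methoxyphenyl)-4-oxo-4H-chromen-6-yl]acetaldehyde F6. Pinnick oxidation (NaClO2, NaH2PO4, 2-methyl-2-butene) gives 2-[5,7-bis(benzyloxy)-2-(4-methoxyphenyl)-4-oxo-4H-chromen-6-yl]acetic acid F7, and tert-butyl ester formation (Boc2O, DMAP, t-BuOH) returns to the route at 6.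

**Step 7.** The enolate may add in conjugate fashion to the pyranone ring and open it, or the hindered enolate may react too slowly with the ester. The fallback replaces the Claisen condensation by an aldol addition and oxidation. It sets out from 12: NaBH4 (MeOH, 0 °C) reduces the activated ester to 2-[4-(benzyloxy)phenyl]-6-(hydroxymethyl)-4H-pyran-4-one F8, and MnO2 (CH2Cl2) gives 6-[4-(benzyloxy)phenyl]-4-oxo-4H-pyran-2-carbaldehyde F9. The lithium enolate of 6 (LiN(SiMe3)2, THF, −78 °C) adds to the far more electrophilic aldehyde to give tert-butyl 2-[5,7-bis(benzyloxy)-2-(4-methoxyphenyl)-4-oxo-4H-chromen-6-yl]-3-{6-[4-(benzyloxy)phenyl]-4-oxo-4H-pyran-2-yl}-3-hydroxypropanoate F10 (mixture of racemic diastereomers). Dess–Martin oxidation returns to the route at 13.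

**Step 8.** The acid may remove the 5-O-benzyl group, which sits peri to the carbonyl, or shift it onto carbon, before the tert-butyl ester is fully cleaved. The fallback avoids acid by using an ethyl ester and a Krapcho dealkoxycarbonylation. It sets out from 4: coupling with ethyl (bromozincio)acetate under the conditions of step 4 gives ethyl 2-[5,7-bis(benzyloxy)-2-(4-methoxyphenyl)-4-oxo-4H-chromen-6-yl]acetate F11. Claisen condensation with 12 as in step 7 gives ethyl 2-[5,7-bis(benzyloxy)-2-(4-methoxyphenyl)-4-oxo-4H-chromen-6-yl]-3-{6-[4-(benzyloxy)phenyl]-4-oxo-4H-pyran-2-yl}-3-oxopropanoate F12 (racemic). Heating with LiCl in wet DMSO (130 °C) returns to the route at 15.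

## Further compounds

F1 | step 11 | 5-(benzyloxy)-2-[4-(benzyloxy)phenyl]-7-methoxy-4H-chromen-4-one | COc1cc(OCc2ccccc2)c2c(=O)cc(-c3ccc(OCc4ccccc4)cc3)oc2c1
F2 | step 11 | 5-(benzyloxy)-2-[4-(benzyloxy)phenyl]-8-iodo-7-methoxy-4H-chromen-4-one | COc1cc(OCc2ccccc2)c2c(=O)cc(-c3ccc(OCc4ccccc4)cc3)oc2c1I
F3 | step 11 | 5-(benzyloxy)-2-[4-(benzyloxy)phenyl]-7-methoxy-8-(4,4,5,5-tetramethyl-1,3,2-dioxaborolan-2-yl)-4H-chromen-4-one | COc1cc(OCc2ccccc2)c2c(=O)cc(-c3ccc(OCc4ccccc4)cc3)oc2c1B1OC(C)(C)C(C)(C)O1
F4 | step 11 | 5,7-bis(benzyloxy)-6-{5-(benzyloxy)-2-[4-(benzyloxy)phenyl]-7-methoxy-4-oxo-4H-chromen-8-yl}-2-(4-methoxyphenyl)-4H-chromen-4-one | COc1ccc(cc1)-c1cc(=O)c2c(OCc3ccccc3)c(-c3c(OC)cc(OCc4ccccc4)c4c(=O)cc(-c5ccc(OCc6ccccc6)cc5)oc34)c(OCc3ccccc3)cc2o1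
F5 | step 4 | 6-allyl-5,7-bis(benzyloxy)-2-(4-methoxyphenyl)-4H-chromen-4-one | COc1ccc(cc1)-c1cc(=O)c2c(OCc3ccccc3)c(CC=C)c(OCc3ccccc3)cc2o1
F6 | step 4 | 2-[5,7-bis(benzyloxy)-2-(4-methoxyphenyl)-4-oxo-4H-chromen-6-yl]acetaldehyde | COc1ccc(cc1)-c1cc(=O)c2c(OCc3ccccc3)c(CC=O)c(OCc3ccccc3)cc2o1
F7 | step 4 | 2-[5,7-bis(benzyloxy)-2-(4-methoxyphenyl)-4-oxo-4H-chromen-6-yl]acetic acid | COc1ccc(cc1)-c1cc(=O)c2c(OCc3ccccc3)c(CC(O)=O)c(OCc3ccccc3)cc2o1
F8 | step 7 | 2-[4-(benzyloxy)phenyl]-6-(hydroxymethyl)-4H-pyran-4-one | OCc1cc(=O)cc(-c2ccc(OCc3ccccc3)cc2)o1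
F9 | step 7 | 6-[4-(benzyloxy)phenyl]-4-oxo-4H-pyran-2-carbaldehyde | O=Cc1cc(=O)cc(-c2ccc(OCc3ccccc3)cc2)o1
F10 | step 7 | tert-butyl 2-[5,7-bis(benzyloxy)-2-(4-methoxyphenyl)-4-oxo-4H-chromen-6-yl]-3-{6-[4-(benzyloxy)phenyl]-4-oxo-4H-pyran-2-yl}-3-hydroxypropanoate (mixture of racemic diastereomers) | COc1ccc(cc1)-c1cc(=O)c2c(OCc3ccccc3)c(C(C(=O)OC(C)(C)C)C(O)c3cc(=O)cc(-c4ccc(OCc5ccccc5)cc4)o3)c(OCc3ccccc3)cc2o1
F11 | step 8 | ethyl 2-[5,7-bis(benzyloxy)-2-(4-methoxyphenyl)-4-oxo-4H-chromen-6-yl]acetate | COc1ccc(cc1)-c1cc(=O)c2c(OCc3ccccc3)c(CC(=O)OCC)c(OCc3ccccc3)cc2o1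
F12 | step 8 | ethyl 2-[5,7-bis(benzyloxy)-2-(4-methoxyphenyl)-4-oxo-4H-chromen-6-yl]-3-{6-[4-(benzyloxy)phenyl]-4-oxo-4H-pyran-2-yl}-3-oxopropanoate (racemic) | COc1ccc(cc1)-c1cc(=O)c2c(OCc3ccccc3)c(C(C(=O)OCC)C(=O)c3cc(=O)cc(-c4ccc(OCc5ccccc5)cc4)o3)c(OCc3ccccc3)cc2o1
A1 | alternative 1 | 5''-O-methyl ether of the target, 6,8''-linked | COc1ccc(cc1)-c1cc(=O)c2c(O)c(-c3c(OC)cc(OC)c4c(=O)cc(-c5ccc(O)cc5)oc34)c(O)cc2o1
A2 | alternative 1 | 8,8''-linked isomer of A1, 5,7-dihydroxy-8-[2-(4-hydroxyphenyl)-5,7-dimethoxy-4-oxo-4H-chromen-8-yl]-2-(4-methoxyphenyl)-4H-chromen-4-one | COc1ccc(cc1)-c1cc(=O)c2c(O)cc(O)c(-c3c(OC)cc(OC)c4c(=O)cc(-c5ccc(O)cc5)oc34)c2o1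
A3 | alternative 2 | O5,O7''-methylene-bridged 6,8''-biflavone tribenzyl ether | COc1ccc(cc1)-c1cc(=O)c2c3OCOc4cc(OCc5ccccc5)c5c(=O)cc(-c6ccc(OCc7ccccc7)cc6)oc5c4-c3c(OCc3ccccc3)cc2o1
A4 | alternative 2 | O5,O7''-methylene-bridged bis-flavone 8''-iodide, tribenzyl ether | COc1ccc(cc1)-c1cc(=O)c2c(OCOc3cc(OCc4ccccc4)c4c(=O)cc(-c5ccc(OCc6ccccc6)cc5)oc4c3I)cc(OCc3ccccc3)cc2o1
A5 | alternative 3 | 2',6'-dihydroxy-4'-methoxy-3'-(5,7-dibenzyloxy-4'-methoxyflavon-6-yl)-4-benzyloxychalcone | O=C(/C=C/c1ccc(OCc2ccccc2)cc1)c1c(O)cc(OC)c(-c2c(OCc3ccccc3)cc3oc(-c4ccc(OC)cc4)cc(=O)c3c2OCc2ccccc2)c1O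
A6 | alternative 3 | 3-(5,7-dibenzyloxy-4'-methoxyflavon-6-yl)-4-methoxy-6-[(3E)-4-(4-benzyloxyphenyl)-2-oxobut-3-enyl]-2H-pyran-2-one | COc1cc(CC(=O)/C=C/c2ccc(OCc3ccccc3)cc2)oc(=O)c1-c1c(OCc2ccccc2)cc2oc(cc(=O)c2c1OCc1ccccc1)-c1ccc(OC)cc1
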